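The route rests on cutting ring B at the neighbouring pair C9/C10: C9 carries C11, C10 is the quaternary methyl-bearing fusion carbon, and C8 next to C9 must be oxygenated to become the exocyclic alkene. One copper-catalysed operation adds a silylmethyl Grignard reagent (masked C11–OH) enantioselectively to C9 of a 2-methylcyclohexenone and lets the C10 magnesium enolate add to an α-silyl ethyl vinyl ketone, forming C9–C11 and C1–C10 with C11 cis to the C10 methyl. The enone precursor is 4,4-dimethoxy-2-methylcyclohex-2-enone, a partly hydrogenated quinone monoketal whose ketal is the future C8. Ring A then closes by aldol condensation, and umbelliferone is attached last.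

Key step: step 6

Atom labels C1–C12 follow drimane numbering of the decalin: C3 carbinol, C4 gem-dimethyl, C5 and C10 ring fusion, C8 carrying the C12 methylene, C9 carrying C11.

The ferrocenyl diphosphine enantiomer is chosen to deliver the silylmethyl group to the face of C9 that leads to (2S,3S)-11.

Step 1
Reactants: 1 4-methoxy-2-methylphenol
Product: 2 4,4-dimethoxy-2-methylcyclohexa-2,5-dien-1-one
Conditions: PhI(OAc)2, MeOH, 0 °C
Reagents that add atoms: methanol, CO
Why: Oxidative dearomatisation of a para-alkoxyphenol, in which the hypervalent iodine reagent generates a phenoxonium ion that methanol captures at the methoxy-bearing carbon to give the quinone monoketal.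

Step 2
Reactants: 2 4,4-dimethoxy-2-methylcyclohexa-2,5-dien-1-one
Product: 3 4,4-dimethoxy-2-methylcyclohex-2-en-1-one
Conditions: H2 (1 atm), RhCl(PPh3)3 (5 mol%), toluene, rt
Reagents that add atoms: none
Why: Chemoselective homogeneous hydrogenation, since RhCl(PPh3)3 reduces the unhindered disubstituted alkene of a cross-conjugated dienone far faster than the methyl-bearing trisubstituted one and, unlike heterogeneous palladium, does not hydrogenolyse the ketal or aromatise the ring.

Step 3
Reactants: 4 (chloromethyl)dimethyl(propan-2-yloxy)silane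
Product: 5 {[dimethyl(propan-2-yloxy)silyl]methyl}magnesium chloride (titrated ether solution)
Conditions: Mg turnings, BrCH2CH2Br (cat.), Et2O, reflux
Reagents that add atoms: magnesium, [Mg]
Why: Grignard formation by magnesium insertion into an α-silyl C–Cl bond; the branched alkoxy group on silicon resists attack by the reagent formed, and ether is used instead of THF so that no strongly coordinating solvent enters the copper catalysis of step 6.

Step 4
Reactants: 6 (1-bromoethenyl)trimethylsilane
Product: 8 2-(trimethylsilyl)pent-1-en-3-ol (racemic), via [1-(trimethylsilyl)ethenyl]magnesium bromide 7 (not isolated)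
Conditions: Mg turnings, THF, reflux; then propanal, 0 °C; aq. NH4Cl
Reagents that add atoms: propanal, CCC=O
Why: Grignard formation from the α-bromovinylsilane and 1,2-addition to the aldehyde give the allylic alcohol, whose stereocentre is removed in step 5.

Step 5
Reactants: 8 2-(trimethylsilyl)pent-1-en-3-ol
Product: 9 2-(trimethylsilyl)pent-1-en-3-one
Conditions: CrO3, H2SO4, H2O, acetone, 0 °C
Reagents that add atoms: none
Why: Jones oxidation of a secondary allylic alcohol, run in acid because the α-silyl enone is stable there but sensitive to base and nucleophiles; the product is distilled and used fresh.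

Step 6
Reactants: 3 4,4-dimethoxy-2-methylcyclohex-2-en-1-one; 5 {[dimethyl(propan-2-yloxy)silyl]methyl}magnesium chloride; 9 2-(trimethylsilyl)pent-1-en-3-one
Product: 11 (2S,3S)-3-{[dimethyl(propan-2-yloxy)silyl]methyl}-4,4-dimethoxy-2-methyl-2-[3-oxo-2-(trimethylsilyl)pentyl]cyclohexan-1-one (both epimers at the silicon-bearing side-chain carbon), via chloromagnesium enolate 10 (not isolated)
Conditions: CuBr·SMe2 (5 mol%), 1-[2-(diphenylphosphino)ferrocenyl]ethyldicyclohexylphosphine (Josiphos, 6 mol%) of the handedness that delivers (3S)-10, t-BuOMe, −78 °C, slow addition of 5 (1.15 equiv); then 9 (1.3 equiv), THF, −78 → −20 °C; aq. NH4Cl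
Reagents that add atoms: none
Why: The monovalent copper–diphosphine complex is transmetallated by 5, binds the enone as a π-complex and transfers the silylmethyl group to C9 through a trivalent copper intermediate that reductively eliminates, which leaves magnesium enolate 10 with its double bond fixed between C5 and C10; 10 then adds in Michael fashion to 9, whose silicon stabilises the new enolate and so suppresses proton exchange and oligomerisation of the acceptor. The closest known reaction type is the copper-catalysed asymmetric conjugate addition of Grignard reagents to 2-methylcycloalkenones with electrophilic capture of the tetrasubstituted enolate, joined to the established Michael capture of such enolates by α-silyl vinyl ketones. No ring is closed here, because ring A is left for the aldol condensation of step 7. C9 is set by the chiral ligand, which differentiates the enone faces in the copper π-complex, and C10 by the substrate, since the C9 silylmethyl group lies pseudoaxial beside the C10 methyl to avoid allylic strain and 9 therefore attacks the opposite face, placing C11 cis to the C10 methyl. The step needs 1,4- rather than 1,2-addition and reaction at C10 only, which the soft copper nucleophile at −78 °C with slow addition of 5 and the regiodefined enolate (C6 is never deprotonated) secure, while the C8 ketal is too poor a leaving group to be lost and the epimers at the silicon-bearing C2 vanish in step 7.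

Step 7
Reactants: 11 (2S,3S)-3-{[dimethyl(propan-2-yloxy)silyl]methyl}-4,4-dimethoxy-2-methyl-2-[3-oxo-2-(trimethylsilyl)pentyl]cyclohexan-1-one
Product: 13 (4aS,5R)-5-(hydroxymethyl)-6,6-dimethoxy-1,4a-dimethyl-4,4a,5,6,7,8-hexahydronaphthalen-2(3H)-one, via methoxysilane enone 12 (not isolated)
Conditions: NaOMe (0.5 equiv), MeOH, 60 °C; then AcOH (0.5 equiv), KF, KHCO3, 30% H2O2, THF/MeOH, rt
Reagents that add atoms: hydrogen peroxide, OO
Why: Methoxide removes the α-silyl group and the freed 1,5-diketone closes ring A by intramolecular aldol condensation (the second half of a Robinson annulation, 6-(enolendo)-exo-trig addition then dehydration) while the silicon ether exchanges to the methoxysilane, after which Tamao oxidation converts the C11–Si bond into C11–OH under bicarbonate-buffered peroxide that is too weakly basic to epoxidise the fully substituted enone or to touch the ketal.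

Step 8
Reactants: 13 (4aS,5R)-5-(hydroxymethyl)-6,6-dimethoxy-1,4a-dimethyl-4,4a,5,6,7,8-hexahydronaphthalen-2(3H)-one
Product: 14 (4aS,5R)-6,6-dimethoxy-1,4a-dimethyl-5-({[tri(propan-2-yl)silyl]oxy}methyl)-4,4a,5,6,7,8-hexahydronaphthalen-2(3H)-one
Conditions: i-Pr3SiCl, imidazole, DMF, rt
Reagents that add atoms: chlorotri(propan-2-yl)silane, CC(C)[Si](Cl)(C(C)C)C(C)C
Why: Silylation of the primary alcohol under imidazole catalysis; the triisopropylsilyl ether is chosen because it withstands dissolving metal, hydride, the mild acid of steps 11 and 12, amide base and ylide.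

Step 9
Reactants: 14 (4aS,5R)-6,6-dimethoxy-1,4a-dimethyl-5-({[tri(propan-2-yl)silyl]oxy}methyl)-4,4a,5,6,7,8-hexahydronaphthalen-2(3H)-one
Product: 16 (4aR,5R,8aS)-6,6-dimethoxy-1,1,4a-trimethyl-5-({[tri(propan-2-yl)silyl]oxy}methyl)octahydronaphthalen-2(1H)-one, via lithium enolate 15 (not isolated)
Conditions: Li (2.1 equiv), NH3(l)/THF, t-BuOH (1.0 equiv), −78 °C; then MeI, −78 → −33 °C; H2O
Reagents that add atoms: iodomethane, CI
Why: Reductive alkylation of the enone: lithium in ammonia with one equivalent of proton donor reduces the enone, C5 is protonated axially so that H5 ends trans to the C10 methyl (trans-decalin), and the regiospecific C3–C4 lithium enolate 15 is C-methylated at C4 to complete the gem-dimethyl group.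

Step 10
Reactants: 16 (4aR,5R,8aS)-6,6-dimethoxy-1,1,4a-trimethyl-5-({[tri(propan-2-yl)silyl]oxy}methyl)octahydronaphthalen-2(1H)-one
Product: 17 (2S,4aR,5R,8aS)-6,6-dimethoxy-1,1,4a-trimethyl-5-({[tri(propan-2-yl)silyl]oxy}methyl)decahydronaphthalen-2-ol
Conditions: LiBH(s-Bu)3, THF, −78 °C; then aq. NaOH, H2O2, 0 °C
Reagents that add atoms: none
Why: The bulky trialkylborohydride attacks the C3 carbonyl along the equatorial trajectory, avoiding the axial hydrogens at C1 and C5, and so gives the axial alcohol (OH trans to the C10 methyl, cis to H5) required by the target, the known outcome for 4,4-dimethyl-3-oxo trans-decalins.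

Step 11
Reactants: 17 (2S,4aR,5R,8aS)-6,6-dimethoxy-1,1,4a-trimethyl-5-({[tri(propan-2-yl)silyl]oxy}methyl)decahydronaphthalen-2-ol
Product: 18 (1R,4aS,6S,8aR)-6-hydroxy-5,5,8a-trimethyl-1-({[tri(propan-2-yl)silyl]oxy}methyl)octahydronaphthalen-2(1H)-one
Conditions: pyridinium p-toluenesulfonate (cat.), acetone/H2O, 40 °C
Reagents that add atoms: water, O
Why: Acid-catalysed hydrolysis of an acyclic dimethyl ketal proceeds under buffered conditions that leave the primary triisopropylsilyl ether alone, and C9, now next to a carbonyl, keeps its configuration because its substituent is already equatorial.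

Step 12
Reactants: 18 (1R,4aS,6S,8aR)-6-hydroxy-5,5,8a-trimethyl-1-({[tri(propan-2-yl)silyl]oxy}methyl)octahydronaphthalen-2(1H)-one
Product: 21 (1R,4aS,6S,8aR)-6-hydroxy-5,5,8a-trimethyl-1-({[tri(propan-2-yl)silyl]oxy}methyl)-4a,5,6,7,8,8a-hexahydronaphthalen-2(1H)-one, via bis(trimethylsilyl) derivative 19 (not isolated), via trimethylsilyl ether enone 20 (not isolated)
Conditions: LiN(i-Pr)2 (2.5 equiv), Me3SiCl (3 equiv), THF, −78 °C; then Pd(OAc)2 (1.1 equiv), MeCN, rt; then 1 M HCl, THF, 0 °C
Reagents that add atoms: none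
Why: Saegusa–Ito oxidation: the amide base deprotonates the C7 methylene kinetically (the C9 methine is hindered) and the enolate is silylated in situ together with the C3 hydroxyl, divalent palladium then forms the oxa-π-allyl complex at C7 and β-hydride elimination of H6 gives the C6=C7 enone, and the brief acid wash frees the C3 hydroxyl again.

Step 13
Reactants: 21 (1R,4aS,6S,8aR)-6-hydroxy-5,5,8a-trimethyl-1-({[tri(propan-2-yl)silyl]oxy}methyl)-4a,5,6,7,8,8a-hexahydronaphthalen-2(1H)-one
Product: 22 (2S,4aR,5R,8aS)-1,1,4a-trimethyl-6-methylidene-5-({[tri(propan-2-yl)silyl]oxy}methyl)-1,2,3,4,4a,5,6,8a-octahydronaphthalen-2-ol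
Conditions: Ph3PCH3Br, KOt-Bu, THF, 0 °C → rt
Reagents that add atoms: methyltriphenylphosphonium bromide, C[P+](c1ccccc1)(c1ccccc1)c1ccccc1.[Br-]
Why: Wittig methylenation: the unstabilised ylide adds to the enone carbonyl in 1,2-fashion to give the 6,8(12)-diene, an excess covers the free C3 hydroxyl, and the low temperature disfavours deprotonation at the hindered C9.

Step 14
Reactants: 22 (2S,4aR,5R,8aS)-1,1,4a-trimethyl-6-methylidene-5-({[tri(propan-2-yl)silyl]oxy}methyl)-1,2,3,4,4a,5,6,8a-octahydronaphthalen-2-ol
Product: 23 (2S,4aR,5R,8aS)-5-(hydroxymethyl)-1,1,4a-trimethyl-6-methylidene-1,2,3,4,4a,5,6,8a-octahydronaphthalen-2-ol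
Conditions: Bu4NF, THF, rt
Reagents that add atoms: none
Why: Fluoride-mediated desilylation driven by the strong Si–F bond; neither the diene nor the secondary alcohol is affected.

Step 15
Reactants: 23 (2S,4aR,5R,8aS)-5-(hydroxymethyl)-1,1,4a-trimethyl-6-methylidene-1,2,3,4,4a,5,6,8a-octahydronaphthalen-2-ol; 24 umbelliferone (7-hydroxy-2H-chromen-2-one)
Product: 25 7-{[(1R,4aS,6S,8aR)-6-hydroxy-5,5,8a-trimethyl-2-methylidene-1,2,4a,5,6,7,8,8a-octahydronaphthalen-1-yl]methoxy}-2H-chromen-2-one (CNP0259618.1)
Conditions: PPh3, diisopropyl azodicarboxylate, THF, 0 °C → rt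
Reagents that add atoms: none
Why: Mitsunobu etherification: the primary C11 alcohol is activated as its alkoxyphosphonium ion much faster than the axial C3 alcohol flanked by the gem-dimethyl group, and the acidic phenol of umbelliferone displaces it by SN2 at a carbon that is not stereogenic.

Compound list
1 | 4-methoxy-2-methylphenol | COc1ccc(O)c(C)c1 | starting material
2 | 4,4-dimethoxy-2-methylcyclohexa-2,5-dien-1-one | CC1=CC(OC)(OC)C=CC1=O | intermediate
3 | 4,4-dimethoxy-2-methylcyclohex-2-en-1-one | CC1=CC(OC)(OC)CCC1=O | intermediate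
4 | (chloromethyl)dimethyl(propan-2-yloxy)silane | CC(C)O[Si](C)(C)CCl | starting material
5 | {[dimethyl(propan-2-yloxy)silyl]methyl}magnesium chloride | CC(C)O[Si](C)(C)C[Mg]Cl | intermediate
6 | (1-bromoethenyl)trimethylsilane | C=C(Br)[Si](C)(C)C | starting material
7 | [1-(trimethylsilyl)ethenyl]magnesium bromide | C=C([Mg]Br)[Si](C)(C)C | intermediate
8 | 2-(trimethylsilyl)pent-1-en-3-ol (racemic) | CCC(O)C(=C)[Si](C)(C)C | intermediate
9 | 2-(trimethylsilyl)pent-1-en-3-one | CCC(=O)C(=C)[Si](C)(C)C | intermediate
10 | chloromagnesium (3S)-3-{[dimethyl(propan-2-yloxy)silyl]methyl}-4,4-dimethoxy-2-methylcyclohex-1-en-1-olate | CC1=C(O[Mg]Cl)CCC(OC)(OC)[C@H]1C[Si](C)(C)OC(C)C | intermediate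
11 | (2S,3S)-3-{[dimethyl(propan-2-yloxy)silyl]methyl}-4,4-dimethoxy-2-methyl-2-[3-oxo-2-(trimethylsilyl)pentyl]cyclohexan-1-one (both epimers at the silicon-bearing side-chain carbon) | CCC(=O)C(C[C@@]1(C)[C@H](C[Si](C)(C)OC(C)C)C(OC)(OC)CCC1=O)[Si](C)(C)C | intermediate
12 | (4aS,5S)-6,6-dimethoxy-5-{[methoxy(dimethyl)silyl]methyl}-1,4a-dimethyl-4,4a,5,6,7,8-hexahydronaphthalen-2(3H)-one | COC1(OC)CCC2=C(C)C(=O)CC[C@@]2(C)[C@@H]1C[Si](C)(C)OC | intermediate
13 | (4aS,5R)-5-(hydroxymethyl)-6,6-dimethoxy-1,4a-dimethyl-4,4a,5,6,7,8-hexahydronaphthalen-2(3H)-one | COC1(OC)CCC2=C(C)C(=O)CC[C@@]2(C)[C@@H]1CO | intermediate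
14 | (4aS,5R)-6,6-dimethoxy-1,4a-dimethyl-5-({[tri(propan-2-yl)silyl]oxy}methyl)-4,4a,5,6,7,8-hexahydronaphthalen-2(3H)-one | COC1(OC)CCC2=C(C)C(=O)CC[C@@]2(C)[C@@H]1CO[Si](C(C)C)(C(C)C)C(C)C | intermediate
15 | lithium (4aR,5R,8aS)-6,6-dimethoxy-1,4a-dimethyl-5-({[tri(propan-2-yl)silyl]oxy}methyl)-3,4,4a,5,6,7,8,8a-octahydronaphthalen-2-olate | COC1(OC)CC[C@@H]2C(C)=C(O[Li])CC[C@@]2(C)[C@@H]1CO[Si](C(C)C)(C(C)C)C(C)C | intermediate
16 | (4aR,5R,8aS)-6,6-dimethoxy-1,1,4a-trimethyl-5-({[tri(propan-2-yl)silyl]oxy}methyl)octahydronaphthalen-2(1H)-one | COC1(OC)CC[C@@H]2C(C)(C)C(=O)CC[C@@]2(C)[C@@H]1CO[Si](C(C)C)(C(C)C)C(C)C | intermediate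
17 | (2S,4aR,5R,8aS)-6,6-dimethoxy-1,1,4a-trimethyl-5-({[tri(propan-2-yl)silyl]oxy}methyl)decahydronaphthalen-2-ol | COC1(OC)CC[C@@H]2C(C)(C)[C@@H](O)CC[C@@]2(C)[C@@H]1CO[Si](C(C)C)(C(C)C)C(C)C | intermediate
18 | (1R,4aS,6S,8aR)-6-hydroxy-5,5,8a-trimethyl-1-({[tri(propan-2-yl)silyl]oxy}methyl)octahydronaphthalen-2(1H)-one | O=C1CC[C@@H]2C(C)(C)[C@@H](O)CC[C@@]2(C)[C@@H]1CO[Si](C(C)C)(C(C)C)C(C)C | intermediate
19 | C7=C8 trimethylsilyl enol ether of 18 with the C3 hydroxyl as its trimethylsilyl ether (configurations as in 18) | C[Si](C)(C)OC1=CC[C@@H]2C(C)(C)[C@@H](O[Si](C)(C)C)CC[C@@]2(C)[C@@H]1CO[Si](C(C)C)(C(C)C)C(C)C | intermediate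
20 | C3 trimethylsilyl ether of enone 21 (configurations as in 21) | O=C1C=C[C@@H]2C(C)(C)[C@@H](O[Si](C)(C)C)CC[C@@]2(C)[C@@H]1CO[Si](C(C)C)(C(C)C)C(C)C | intermediate
21 | (1R,4aS,6S,8aR)-6-hydroxy-5,5,8a-trimethyl-1-({[tri(propan-2-yl)silyl]oxy}methyl)-4a,5,6,7,8,8a-hexahydronaphthalen-2(1H)-one | O=C1C=C[C@@H]2C(C)(C)[C@@H](O)CC[C@@]2(C)[C@@H]1CO[Si](C(C)C)(C(C)C)C(C)C | intermediate
22 | (2S,4aR,5R,8aS)-1,1,4a-trimethyl-6-methylidene-5-({[tri(propan-2-yl)silyl]oxy}methyl)-1,2,3,4,4a,5,6,8a-octahydronaphthalen-2-ol | C=C1C=C[C@@H]2C(C)(C)[C@@H](O)CC[C@@]2(C)[C@@H]1CO[Si](C(C)C)(C(C)C)C(C)C | intermediate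
23 | (2S,4aR,5R,8aS)-5-(hydroxymethyl)-1,1,4a-trimethyl-6-methylidene-1,2,3,4,4a,5,6,8a-octahydronaphthalen-2-ol | C=C1C=C[C@@H]2C(C)(C)[C@@H](O)CC[C@@]2(C)[C@@H]1CO | intermediate
24 | umbelliferone (7-hydroxy-2H-chromen-2-one) | O=c1ccc2ccc(O)cc2o1 | starting material
25 | 7-{[(1R,4aS,6S,8aR)-6-hydroxy-5,5,8a-trimethyl-2-methylidene-1,2,4a,5,6,7,8,8a-octahydronaphthalen-1-yl]methoxy}-2H-chromen-2-one | C=C1C=C[C@@H]2C(C)(C)[C@@H](O)CC[C@@]2(C)[C@@H]1COc1ccc2ccc(=O)oc2c1 | target

Total step count: 15. Longest linear sequence: 12 steps (steps 1, 2 and 6 to 15, from 1).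

Steps most likely to fail

Step 6. The hindered, fully substituted magnesium enolate may add to 9 too slowly at the low temperature that the enantioselective addition tolerates, so that proton transfer overtakes the Michael capture and the coupling stops after the first bond. The fallback separates the two events and sets out from 3 and 5. The copper-catalysed addition is run alone and quenched with aqueous NH4Cl to give the ketone (3S)-3-{[dimethyl(propan-2-yloxy)silyl]methyl}-4,4-dimethoxy-2-methylcyclohexan-1-one F1 (C2 epimers, of no consequence). This ketone then enters a classical Robinson annulation with commercial pent-1-en-3-one (NaOMe, MeOH, 0 → 60 °C). The more substituted thermodynamic enolate should add at C10 anti to the C9 substituent, and the adduct condenses in the same flask to methoxysilane 12. Tamao oxidation as in step 7 brings the material back to the route at 13.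

Step 13. The basic ylide may deprotonate C9 of the β-silyloxy enone, and β-elimination of the silyloxy group would then compete with carbonyl addition. The fallback sets out from 21 and uses a Peterson olefination with a non-basic organocerium reagent. Me3SiCH2Li/CeCl3 (THF, −78 °C) adds to the carbonyl to give the C8 tertiary allylic β-hydroxysilane F2 (C8 epimers, both of which eliminate to the same alkene). KH in THF then triggers syn-elimination of trimethylsilanolate, which returns to the route at 22.

Step 15. Displacement at the β-branched C11 may be slow, so that loss of the C9 proton from the alkoxyphosphonium intermediate (elimination toward C9) wins before the phenoxide attacks. The fallback sets out from 23 and forms the aryl–oxygen bond instead of the alkyl–oxygen bond. Copper-mediated oxidative O-arylation (Chan–Lam coupling) of the primary alcohol with commercial (2-oxo-2H-chromen-7-yl)boronic acid (Cu(OAc)2, 4-(dimethylamino)pyridine, 4 Å molecular sieves, CH2Cl2, O2, rt) leaves C11 unactivated and arrives directly at 25. No new intermediate is made on the way (F0).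

Further compounds
F1 | step 6 | (3S)-3-{[dimethyl(propan-2-yloxy)silyl]methyl}-4,4-dimethoxy-2-methylcyclohexan-1-one (C2 epimers) | CC1C(=O)CCC(OC)(OC)[C@H]1C[Si](C)(C)OC(C)C
F2 | step 13 | adduct of 21 carrying OH and CH2SiMe3 at C8 (C8 epimers, other centres as in 21) | C[Si](C)(C)CC1(O)C=C[C@@H]2C(C)(C)[C@@H](O)CC[C@@]2(C)[C@@H]1CO[Si](C(C)C)(C(C)C)C(C)C
F0 | step 15 | none | none
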